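Ring A of the drimane core (C1–C5 and C10) is disconnected at C4–C5, C1–C10 and C2–C3: C4 is the α-carbon of an isobutyrate, C5 and C10 are the β- and α-carbons of 2-methylcyclohex-2-enone (its carbonyl is C9), and C1–C2 is an acrylate. In one flask a catalytic enantioselective Mukaiyama–Michael addition sets C5, the liberated C10 enolate adds to the acrylate trans to the C5 substituent, and Dieckmann acylation of the phenyl ester closes ring A. The precursors are the enone, the silyl ketene acetal of phenyl isobutyrate and tert-butyl acrylate. The β-keto ester formed masks C3 while the C9 ketone of ring B is converted into C8(OH)CH3 and C9–C11H2–O–coumarin.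

Key step: step 2

Remarks on the chemistry:
- Locants are drimane locants (ring A = C1–C5 and C10; ring B = C5–C10; C11 on C9; C12 on C8). Drimane-type names give skeleton and locants only; configuration is defined by the CIP descriptors and the SMILES (the target belongs to the ent-drimane series: 3R,5S,8S,9R,10R).
- In step 2, the enantiomer of the oxazaborolidinium ion is chosen to leave the Si face of the enone β-carbon open.

Step 1
Reactants: 1 phenyl isobutyrate
Product: 2 trimethyl[(2-methyl-1-phenoxyprop-1-en-1-yl)oxy]silane (silyl ketene acetal of phenyl isobutyrate)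
Conditions: LiN(iPr)2, Me3SiCl, THF, −78 °C → rt (ester added to the amide/silyl chloride mixture); distillation
Reagents that add atoms: chlorotrimethylsilane, C[Si](C)(C)Cl
Why: O-silylation of an ester enolate; trapping in situ at −78 °C keeps the phenyl ester enolate from losing phenoxide to give a ketene.

Step 2
Reactants: 2 silyl ketene acetal of phenyl isobutyrate, 3 2-methylcyclohex-2-en-1-one, 4 tert-butyl acrylate
Product: 8 tert-butyl (5R,10R)-4,4,10-trimethyl-3,9-dioxo-trans-decalin-2-carboxylate (C2 epimers/enol), via silyl enol ether 5 (not isolated), via potassium enolate 6 (not isolated), via ester enolate 7 (not isolated)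
Conditions: 3,3-diphenyl-1-(2-methylphenyl)tetrahydro-1H,3H-pyrrolo[1,2-c][1,3,2]oxazaborole (20 mol %, used as whichever enantiomer delivers (S)-5), HNTf2 (20 mol %), Ph3PO (25 mol %), toluene, −20 °C; then THF, KOtBu (1.2 equiv), −40 °C; then 4 (1.0 equiv, slow addition), −78 → 0 °C; aq NH4Cl
Reagents that add atoms: none
Why: Proposed new method: the protonated oxazaborolidine activates the enone for Mukaiyama–Michael addition of 2 at the β-carbon (C4–C5) and silyl transfer parks the ketone as the C9=C10 enol ether 5; tert-butoxide then attacks silicon, not the phenyl ester shielded by its quaternary α-carbon, to free the regiodefined enolate 6, which adds to 4 (C10–C1) to give ester enolate 7, and 7 acylates on the phenyl ester (C2–C3) with loss of phenoxide. The closest known reactions are the oxazaborolidinium-catalysed enantioselective Mukaiyama–Michael addition of isobutyrate silyl ketene acetals to unsubstituted cycloalkenones, alkoxide cleavage of silyl enol ethers to regiodefined enolates, and Michael–Michael–ring-closure annulations of enolates with acrylates; the combination on an α-methyl enone with a phenyl ester ketene acetal has not been shown. Ring A (C1–C5 and C10) closes by 6-exo-trig Dieckmann acylation through a chair in which both side chains on ring B are equatorial. C5 is set by the catalyst, which is expected to shield the Re face of the enone β-carbon so that 2 adds to the Si face; C10 is set by the substrate, because 4 approaches enolate 6 anti to the bulky C5 substituent, which gives the trans relationship of C5-H and C10-CH3 (C2 is uncontrolled and is removed in step 5). The step needs Michael addition of 6 to outrun its intramolecular O-acylation, and ring closure of 7 to outrun a second acrylate addition; slow addition of one equivalent of the hindered tert-butyl acrylate at −78 °C, the activated phenyl ester and the irreversible formation of the stabilised β-keto ester enolate of 8 are meant to secure this.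

Step 3
Reactants: 8 tert-butyl (5R,10R)-4,4,10-trimethyl-3,9-dioxo-trans-decalin-2-carboxylate
Product: 9 tert-butyl (5R,10R)-4,4,8,10-tetramethyl-3,9-dioxo-trans-decalin-2-carboxylate (C2 and C8 epimers)
Conditions: LiN(iPr)2 (2.2 equiv), THF, −78 °C; MeI (1.05 equiv), −78 → −30 °C; aq NH4Cl
Reagents that add atoms: iodomethane, CI
Why: Regioselective alkylation of a bis-enolate: the first equivalent of base turns the β-keto ester into its chelated enolate (which masks C2/C3), the second deprotonates C8, the only α-position of the C9 ketone that bears hydrogen, and MeI reacts at this far more basic ketone enolate; the C8 configuration is irrelevant because C8 becomes sp2 in step 4.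

Step 4
Reactants: 9 tert-butyl (5R,10R)-4,4,8,10-tetramethyl-3,9-dioxo-trans-decalin-2-carboxylate
Product: 10 tert-butyl (5S,10R)-4,4,8,10-tetramethyl-3-oxo-9-(trifluoromethanesulfonyloxy)-trans-decal-8-ene-2-carboxylate (C2 epimers)
Conditions: KN(SiMe3)2 (2.2 equiv), THF, −78 → −20 °C; PhNTf2 (1.05 equiv), −78 → 0 °C; aq NH4Cl
Reagents that add atoms: N-phenylbis(trifluoromethanesulfonimide), O=S(=O)(N(c1ccccc1)S(=O)(=O)C(F)(F)F)C(F)(F)F
Why: Enol triflate formation on the bis-enolate: C10 is quaternary, so the C9 ketone can only enolise towards C8, and this ketone enolate is sulfonylated by one equivalent of the mild triflyl donor well before the stabilised β-keto ester enolate.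

Step 5
Reactants: 10 tert-butyl (5S,10R)-4,4,8,10-tetramethyl-3-oxo-9-(trifluoromethanesulfonyloxy)-trans-decal-8-ene-2-carboxylate
Product: 11 (5S,10R)-4,4,8,10-tetramethyl-3-oxo-trans-decal-8-en-9-yl trifluoromethanesulfonate
Conditions: CF3CO2H, CH2Cl2, 0 °C → rt; then toluene, 80 °C
Reagents that add atoms: none
Why: Acidolysis of the tert-butyl ester and thermal decarboxylation of the β-keto acid through its enol, conditions that an enol triflate tolerates.

Step 6
Reactants: 11 (5S,10R)-4,4,8,10-tetramethyl-3-oxo-trans-decal-8-en-9-yl trifluoromethanesulfonate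
Product: 12 methyl (5S,10R)-3-oxodrim-8-en-11-oate
Conditions: Pd(OAc)2 (5 mol %), 1,3-bis(diphenylphosphino)propane, CO (1 atm), MeOH, Et3N, DMF, 70 °C
Reagents that add atoms: carbon monoxide, [C-]#[O+]; methanol, CO
Why: Palladium-catalysed methoxycarbonylation of an enol triflate (oxidative addition, CO insertion, methanolysis), which installs C11 on C9 and leaves the C3 ketone alone.

Step 7
Reactants: 12 methyl (5S,10R)-3-oxodrim-8-en-11-oate
Product: 13 methyl (5S,9R,10R)-3-oxodrim-8(12)-en-11-oate (C9-H trans to C10-CH3, ester equatorial)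
Conditions: LiN(iPr)2 (2.5 equiv), THF–HMPA, −78 → −30 °C; AcOH, −78 °C
Reagents that add atoms: none
Why: Deconjugative α-protonation: with the C3 ketone carried as its enolate, the base removes a γ-hydrogen from the C12 methyl group cis to the ester, and kinetic protonation of the dienolate occurs at C9 on the face opposite the axial C10 methyl, which sets C9 with the ester equatorial.

Step 8
Reactants: 13 methyl (5S,9R,10R)-3-oxodrim-8(12)-en-11-oate
Product: 14 methyl (5S,8S,9S,10R)-8,12-epoxy-3-oxodriman-11-oate (epoxide oxygen equatorial on C8, trans to C10-CH3)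
Conditions: mCPBA, NaHCO3, CH2Cl2, 0 °C
Reagents that add atoms: 3-chloroperbenzoic acid, OOC(=O)c1cccc(Cl)c1
Why: Prilezhaev epoxidation of the exocyclic C8=C12 bond from the equatorial side, the axial side being blocked by the syn-axial C10 methyl, which sets C8; the hindered C3 ketone undergoes Baeyer–Villiger oxidation far more slowly than the 1,1-disubstituted alkene is epoxidised.

Step 9
Reactants: 14 methyl (5S,8S,9S,10R)-8,12-epoxy-3-oxodriman-11-oate
Product: 15 (3R,5S,8S,9R,10R)-drimane-3,8,11-triol
Conditions: LiAlH4, THF, 0 °C → reflux; aqueous work-up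
Reagents that add atoms: none
Why: Hydride reduction of three groups at once: the ester gives the C11 carbinol, the epoxide is opened by SN2 attack at primary C12 (the C8–O bond and configuration are untouched, C12 becomes the axial methyl), and axial hydride delivery to the 4,4-dimethyl C3 ketone gives the equatorial alcohol cis to C10-CH3.

Step 10
Reactants: 15 (3R,5S,8S,9R,10R)-drimane-3,8,11-triol, 16 umbelliferone (7-hydroxy-2H-chromen-2-one)
Product: 17 7-{[(3R,5S,8S,9R,10R)-3,8-dihydroxydriman-11-yl]oxy}-2H-chromen-2-one
Conditions: PPh3, DIAD, THF, 0 °C → rt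
Reagents that add atoms: none
Why: Mitsunobu etherification: only the primary C11 alcohol is activated and displaced by the acidic phenol, while the secondary C3-OH next to the gem-dimethyl carbon and the tertiary C8-OH do not react.

Step 11
Reactants: 17 7-{[(3R,5S,8S,9R,10R)-3,8-dihydroxydriman-11-yl]oxy}-2H-chromen-2-one, 18 angelic acid ((2Z)-2-methylbut-2-enoic acid)
Product: 19 (3R,5S,8S,9R,10R)-8-hydroxy-11-[(2-oxo-2H-chromen-7-yl)oxy]driman-3-yl (2Z)-2-methylbut-2-enoate (CNP0189964.2)
Conditions: 18, 2,4,6-trichlorobenzoyl chloride, Et3N, toluene, rt; then 17, 80 °C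
Reagents that add atoms: none
Why: Yamaguchi-type esterification through the mixed anhydride with 2,4,6-trichlorobenzoic acid, which acylates the hindered secondary C3-OH without a nucleophilic catalyst that would isomerise the angeloyl group to tigloyl; the tertiary C8-OH is not acylated.

Compound list
1 | phenyl isobutyrate (phenyl 2-methylpropanoate) | CC(C)C(=O)Oc1ccccc1 | starting material
2 | trimethyl[(2-methyl-1-phenoxyprop-1-en-1-yl)oxy]silane | CC(C)=C(Oc1ccccc1)O[Si](C)(C)C | intermediate
3 | 2-methylcyclohex-2-en-1-one | CC1=CCCCC1=O | starting material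
4 | tert-butyl acrylate | C=CC(=O)OC(C)(C)C | starting material
5 | phenyl 2-methyl-2-[(1S)-2-methyl-3-(trimethylsilyloxy)cyclohex-2-en-1-yl]propanoate | CC1=C(O[Si](C)(C)C)CCC[C@@H]1C(C)(C)C(=O)Oc1ccccc1 | intermediate
6 | potassium (3S)-2-methyl-3-(2-methyl-1-oxo-1-phenoxypropan-2-yl)cyclohex-1-en-1-olate | CC1=C([O-])CCC[C@@H]1C(C)(C)C(=O)Oc1ccccc1.[K+] | intermediate
7 | potassium ester enolate of tert-butyl 3-[(1R,2S)-1-methyl-2-(2-methyl-1-oxo-1-phenoxypropan-2-yl)-6-oxocyclohexyl]propanoate | CC(C)(C)OC([O-])=CC[C@]1(C)[C@H](CCCC1=O)C(C)(C)C(=O)Oc1ccccc1.[K+] | intermediate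
8 | tert-butyl (5R,10R)-4,4,10-trimethyl-3,9-dioxo-trans-decalin-2-carboxylate (C2 epimers/enol) | CC(C)(C)OC(=O)C1C[C@]2(C)[C@H](CCCC2=O)C(C)(C)C1=O | intermediate
9 | tert-butyl (5R,10R)-4,4,8,10-tetramethyl-3,9-dioxo-trans-decalin-2-carboxylate (C2 and C8 epimers) | CC(C)(C)OC(=O)C1C[C@]2(C)[C@H](CCC(C)C2=O)C(C)(C)C1=O | intermediate
10 | tert-butyl (5S,10R)-4,4,8,10-tetramethyl-3-oxo-9-(trifluoromethanesulfonyloxy)-trans-decal-8-ene-2-carboxylate (C2 epimers) | CC(C)(C)OC(=O)C1C[C@]2(C)[C@H](CCC(C)=C2OS(=O)(=O)C(F)(F)F)C(C)(C)C1=O | intermediate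
11 | (5S,10R)-4,4,8,10-tetramethyl-3-oxo-trans-decal-8-en-9-yl trifluoromethanesulfonate | O=C1CC[C@]2(C)[C@H](CCC(C)=C2OS(=O)(=O)C(F)(F)F)C1(C)C | intermediate
12 | methyl (5S,10R)-3-oxodrim-8-en-11-oate | O=C1CC[C@]2(C)[C@H](CCC(C)=C2C(=O)OC)C1(C)C | intermediate
13 | methyl (5S,9R,10R)-3-oxodrim-8(12)-en-11-oate | O=C1CC[C@]2(C)[C@H](CCC(=C)[C@H]2C(=O)OC)C1(C)C | intermediate
14 | methyl (5S,8S,9S,10R)-8,12-epoxy-3-oxodriman-11-oate | O=C1CC[C@]2(C)[C@H](CC[C@@]3(CO3)[C@H]2C(=O)OC)C1(C)C | intermediate
15 | (3R,5S,8S,9R,10R)-drimane-3,8,11-triol | O[C@@H]1CC[C@]2(C)[C@H](CC[C@](C)(O)[C@H]2CO)C1(C)C | intermediate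
16 | umbelliferone (7-hydroxy-2H-chromen-2-one) | Oc1ccc2ccc(=O)oc2c1 | starting material
17 | 7-{[(3R,5S,8S,9R,10R)-3,8-dihydroxydriman-11-yl]oxy}-2H-chromen-2-one | O[C@@H]1CC[C@]2(C)[C@H](CC[C@](C)(O)[C@H]2COc2ccc3ccc(=O)oc3c2)C1(C)C | intermediate
18 | angelic acid ((2Z)-2-methylbut-2-enoic acid) | C/C=C(/C)C(=O)O | starting material
19 | (3R,5S,8S,9R,10R)-8-hydroxy-11-[(2-oxo-2H-chromen-7-yl)oxy]driman-3-yl (2Z)-2-methylbut-2-enoate | C/C=C(/C)C(=O)O[C@@H]1CC[C@]2(C)[C@H](CC[C@](C)(O)[C@H]2COc2ccc3ccc(=O)oc3c2)C1(C)C | target

Total step count: 11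
Longest linear sequence: 11 steps (1 → 19)

Steps most likely to fail

Step 2 (proposed new method). The catalysed addition may activate the α-methyl enone too weakly or discriminate its faces poorly. Once the enolate is freed, O-acylation on the phenyl ester or oligomerisation of the acrylate may compete with the Michael addition and the ring closure. The fallback is stepwise, uses known reaction types, sets out from 2 and returns to the route at 8. Acetal 2 is added under oxazaborolidinium catalysis, with (S)-3,3-diphenyl-1-(2-methylphenyl)tetrahydro-1H,3H-pyrrolo[1,2-c][1,3,2]oxazaborole, HNTf2 and Ph3PO, to commercial cyclohex-2-en-1-one, the unsubstituted enone class for which this enantioselective Mukaiyama–Michael addition is established, and the silyl enol ether phenyl 2-methyl-2-[(1S)-3-(trimethylsilyloxy)cyclohex-2-en-1-yl]propanoate F1 is isolated. Fluoride-mediated regiospecific methylation of this enol ether at C10 (benzyltrimethylammonium fluoride, MeI, THF), anti to the C5 substituent, gives phenyl 2-methyl-2-[(1S,2R)-2-methyl-3-oxocyclohexyl]propanoate F2. KOtBu in tert-butanol/THF then equilibrates F2 to its more substituted enolate, which adds to 4 at C10 anti to the C5 substituent. A further equivalent of KOtBu completes the Dieckmann closure to 8.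

Step 10. Displacement at the β-branched C11 oxyphosphonium centre, which is flanked by two quaternary carbons, may be slow, so that elimination or participation of the neighbouring C8 hydroxyl takes over. The fallback sets out from 15 and returns at 17, and forms the aryl–oxygen bond in place of the C11–O bond. It is a Buchwald–Hartwig-type etherification of the primary alcohol of 15 with commercial 7-bromocoumarin (Pd2(dba)3, 2-(di-tert-butylphosphino)-2′,4′,6′-triisopropyl-3,6-dimethoxybiphenyl, Cs2CO3, toluene, 80 °C). This coupling is selective for primary over hindered secondary and tertiary alcohols, and it makes no new compound (F0).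

Step 11. Acylation of the hindered C3 hydroxyl may be incomplete, and the activated angeloyl donor may isomerise from Z to E under the forcing conditions. The fallback sets out from 17 and returns at 19, and builds the Z-alkene on the molecule rather than transferring it. The C3-OH is esterified with 2-[bis(2,2,2-trifluoroethoxy)phosphoryl]propanoic acid (DCC, DMAP, CH2Cl2) to give (3R,5S,8S,9R,10R)-8-hydroxy-11-[(2-oxo-2H-chromen-7-yl)oxy]driman-3-yl 2-[bis(2,2,2-trifluoroethoxy)phosphoryl]propanoate F3. Still–Gennari olefination of this ester with acetaldehyde (KN(SiMe3)2 in excess to allow for the free C8-OH, 18-crown-6, THF, −78 °C) then gives the (Z)-2-methylbut-2-enoate 19.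

Further compounds
F1 | step 2 | phenyl 2-methyl-2-[(1S)-3-(trimethylsilyloxy)cyclohex-2-en-1-yl]propanoate | C1=C(O[Si](C)(C)C)CCC[C@@H]1C(C)(C)C(=O)Oc2ccccc2
F2 | step 2 | phenyl 2-methyl-2-[(1S,2R)-2-methyl-3-oxocyclohexyl]propanoate | C[C@@H]1[C@H](CCCC1=O)C(C)(C)C(=O)Oc2ccccc2
F0 | step 10 | none | none
F3 | step 11 | (3R,5S,8S,9R,10R)-8-hydroxy-11-[(2-oxo-2H-chromen-7-yl)oxy]driman-3-yl 2-[bis(2,2,2-trifluoroethoxy)phosphoryl]propanoate | CC(C(=O)O[C@@H]1CC[C@]2(C)[C@H](CC[C@](C)(O)[C@H]2COc2ccc3ccc(=O)oc3c2)C1(C)C)P(=O)(OCC(F)(F)F)OCC(F)(F)F
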